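## Retrosynthetic overview

1. The target is the methyl ester 15-acetate of the A-series prostaglandin with 5Z and 13E side-chain alkenes (prostanoid numbering: C1 ester, C8 and C12 ring stereocentres, C9 ketone, C10=C11 ring alkene, C15 acetoxy carbon). The enone is an aldol-dehydration retron, so the last operation acetylates an 11,15-diol and expels the C11 oxygen; before that the Z-α-chain is attached at C8 by alkylation and a C8 sulfonyl activator is removed reductively.
2. Key disconnection: the only carbocycle is assembled in one flask from (phenylsulfonyl)acetone (C8–C9–C10) and a cis-4,5-epoxy-2E-decenal (C11–C20). C10–C11 forms by aldol addition of the ketone α,γ-dianion to the aldehyde, then C8–C12 by zerovalent-palladium-catalysed allylic alkylation that opens the vinyl epoxide.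
3. Enabling feature: the C9 carbonyl of the cyclopentenone lies between two enolisable ring carbons (C8 and C10, an acetone 1,3-dinucleophile), C11 is β to it at the aldehyde level, and ring carbon C12 is allylic and 1,4 to the C15 oxygen across the E-C13=C14 alkene. This is the pattern a C14–C15 vinyl epoxide gives when a soft carbanion attacks the allyl terminus remote from the oxygen.
4. Stereochemistry: one catalytic asymmetric epoxidation sets C14 and C15. C15 is kept, C14 is relayed to C12 in the key step while the E-alkene forms, and C8 then follows C12 (trans, thermodynamic).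
5. Ring order: oxirane (step 1, temporary, consumed in step 3), then the cyclopentanone ring (step 3); no other ring is made.

Key step: step 3

Assumption (chemistry): the ring carbinol carbon created in the key step (C11) is formed without control and is carried as a mixture of both epimers until it becomes sp2 in the last step. In the SMILES of those intermediates it carries no stereodescriptor.

## Route

Step 1
Reactants: 1 (2Z)-oct-2-en-1-ol
Product: 2 [(2R,3S)-3-pentyloxiran-2-yl]methanol
Conditions: Ti(OiPr)4 (10 mol %), D-(−)-diethyl tartrate (12 mol %), tBuOOH (2 equiv), 4 Å MS, CH2Cl2, −20 °C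
Reagents that add atoms: tert-butyl hydroperoxide, CC(C)(C)OO
Why: Sharpless asymmetric epoxidation, in which the catalyst formed from Ti(OiPr)4 and the D-tartrate delivers oxygen to the alkene face that makes the oxirane carbon next to the carbinol R, and the Z-geometry is transferred stereospecifically into the cis-oxirane, so the later C14 (relay centre) and C15 (carbinol carbon) are both set in this one catalytic event, which also fixes the enantiomeric purity of the whole route (Z-allylic alcohols are slower and expected to be somewhat less selective than E-ones).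

Step 2
Reactants: 2 [(2R,3S)-3-pentyloxiran-2-yl]methanol; 3 (triphenylphosphoranylidene)acetaldehyde
Product: 5 (2E)-3-[(2R,3S)-3-pentyloxiran-2-yl]prop-2-enal, via epoxy aldehyde 4 (not isolated)
Conditions: TEMPO (10 mol %), PhI(OAc)2 (1.1 equiv), CH2Cl2, 25 °C; then 3 (1.2 equiv), 25 °C
Reagents that add atoms: none
Why: Nitroxyl-catalysed alcohol oxidation stops at the labile α,β-epoxy aldehyde without reagents basic enough to epimerise it, and Wittig olefination with the stabilised formyl ylide in the same flask should give the E-enal under thermodynamic control, with no new stereocentre and the cis-oxirane untouched.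

Step 3
Reactants: 6 1-(phenylsulfonyl)propan-2-one; 5 (2E)-3-[(2R,3S)-3-pentyloxiran-2-yl]prop-2-enal
Product: 9 (2R,3S)-4-hydroxy-3-[(1E,3S)-3-hydroxyoct-1-en-1-yl]-2-(phenylsulfonyl)cyclopentan-1-one (both C4 epimers), via dilithium dianion 7 (not isolated), via aldol adduct 8 (not isolated)
Conditions: LiN(iPr)2 (2.1 equiv), THF, −78 → 0 °C; 5, −78 °C; AcOH (2.1 equiv), −78 → 25 °C; then Pd(PPh3)4 (5 mol %), dppe (5 mol %), 25 → 50 °C, same flask
Reagents that add atoms: none
Why: The α,γ-dianion 7 adds through its more basic γ-carbon (C10) to the aldehyde carbon (C11) of 5 in a 1,2-sense (dianion aldol addition); after neutralisation, zerovalent palladium ionises the vinyl epoxide of 8 with inversion at C14 to a syn,syn π-allyl complex whose C15 alkoxide deprotonates the β-keto sulfone, and the soft C8 carbanion attacks the allyl terminus C12 on the face opposite to palladium (intramolecular Tsuji–Trost alkylation under neutral conditions). The closest known reaction types are the γ-aldol additions of 1,3-dicarbonyl and β-keto sulfone dianions to enals, the neutral palladium-catalysed alkylation of vinyl epoxides at the terminus remote from oxygen, and the palladium-catalysed cyclisation of 3-oxo-6-alkenyl esters bearing an allylic leaving group to 2-acyl-3-vinylcyclopentanones. The cyclopentanone ring is closed at C8–C12 in a 5-(enolendo)-exo attack on the allyl terminus, a mode that is poor for SN2 displacements but established for π-allylpalladium electrophiles, where kinetic O-alkylation to the alkylidene tetrahydrofuran is reversible and drains to the carbocycle. C12 is set by chirality transfer from C14 (inversion on ionisation, inversion on attack, so the new C–C bond forms on the face the epoxide oxygen left, which for the 14R,15S cis-epoxide and the E-C12=C13 alkene should give the 12S centre); the C13=C14 alkene emerges E from the syn,syn-allyl, C15 keeps its C–O bond and configuration, C8 settles trans to the C12 side chain by enolisation, and C11 is formed without control and is erased in step 8. The step needs 1,2- over 1,4-addition of the dianion (hard γ-carbanion at −78 °C), five- over seven-membered closure (the larger ring would require the anti-allyl isomer) and C- over O-alkylation (thermodynamic control under palladium), and the diisopropylamine left from the base is too hindered to intercept the allyl complex.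

Step 4
Reactants: 10 (4-carboxybutyl)triphenylphosphonium bromide; 11 [(tert-butyldimethylsilyl)oxy]acetaldehyde
Product: 14 methyl (5Z)-7-hydroxyhept-5-enoate, via ylide carboxylate 12 (not isolated), via silyloxy heptenoate salt 13 (not isolated)
Conditions: NaN(SiMe3)2 (2.05 equiv), THF, 0 °C; 11, −78 → 25 °C; then HCl in MeOH, 25 °C
Reagents that add atoms: methanol, CO
Why: Salt-free Wittig olefination of the non-stabilised ylide should give the Z-alkene under kinetic control (cis-oxaphosphetane), and methanolic HCl then esterifies the acid (Fischer esterification) and cleaves the primary silyl ether in the same work-up; no stereocentre is formed.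

Step 5
Reactants: 14 methyl (5Z)-7-hydroxyhept-5-enoate
Product: 15 methyl (5Z)-7-bromohept-5-enoate
Conditions: CBr4, PPh3, CH2Cl2, 0 °C
Reagents that add atoms: carbon tetrabromide, BrC(Br)(Br)Br
Why: Appel reaction, in which bromide displaces the alkoxyphosphonium group by SN2 at the primary allylic carbon at 0 °C, which keeps the Z-alkene and creates no stereocentre.

Step 6
Reactants: 9 (2R,3S)-4-hydroxy-3-[(1E,3S)-3-hydroxyoct-1-en-1-yl]-2-(phenylsulfonyl)cyclopentan-1-one; 15 methyl (5Z)-7-bromohept-5-enoate
Product: 16 methyl (5Z)-7-[(1S,2S)-3-hydroxy-2-[(1E,3S)-3-hydroxyoct-1-en-1-yl]-5-oxo-1-(phenylsulfonyl)cyclopentyl]hept-5-enoate (both C3 epimers)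
Conditions: Cs2CO3 (1.1 equiv), DMF, 0 → 25 °C
Reagents that add atoms: none
Why: SN2 C-alkylation of the β-keto sulfone enolate with the primary Z-allylic bromide, in which carbonate ionises only the C8–H (the hydroxyls stay neutral and the enolate blocks β-elimination of the C11 hydroxyl) and the electrophile should approach anti to the adjacent C12 side chain, placing the α-chain trans to it at the new quaternary C8 (either epimer would converge after step 7).

Step 7
Reactants: 16 methyl (5Z)-7-[(1S,2S)-3-hydroxy-2-[(1E,3S)-3-hydroxyoct-1-en-1-yl]-5-oxo-1-(phenylsulfonyl)cyclopentyl]hept-5-enoate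
Product: 17 methyl (5Z)-7-[(1R,2R)-3-hydroxy-2-[(1E,3S)-3-hydroxyoct-1-en-1-yl]-5-oxocyclopentyl]hept-5-enoate (both C3 epimers)
Conditions: SmI2 (2.2 equiv), THF/MeOH, −78 °C; then KOAc, MeOH, 25 °C
Reagents that add atoms: none
Why: Reductive desulfonylation of an α-sulfonyl ketone by single-electron transfer from samarium diiodide should cleave only the activated C8–S bond (ketone, esters and alkenes are not reduced at −78 °C with this stoichiometry), the resulting enolate is protonated at C8, and mild acetate-mediated enolisation equilibrates this centre to the more stable 8,12-trans arrangement (thermodynamic substrate control).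

Step 8
Reactants: 17 methyl (5Z)-7-[(1R,2R)-3-hydroxy-2-[(1E,3S)-3-hydroxyoct-1-en-1-yl]-5-oxocyclopentyl]hept-5-enoate
Product: 19 methyl (5Z)-7-[(1R,2S)-2-[(1E,3S)-3-(acetyloxy)oct-1-en-1-yl]-5-oxocyclopent-3-en-1-yl]hept-5-enoate (target), via diacetate 18 (not isolated)
Conditions: Ac2O, pyridine, DMAP (cat.), CH2Cl2, 0 → 25 °C; then Et3N, 25 °C
Reagents that add atoms: acetic anhydride, CC(=O)OC(C)=O
Why: DMAP-catalysed acetylation of both secondary alcohols is followed by base-induced β-elimination of the 11-acetate through the C9 enolate, so both C11 epimers converge on the C10=C11 enone while the 15-acetate stays; the mild amine base should avoid migration of the ring double bond into conjugation with the side chain, and no stereocentre is formed while C8, C12 and C15 are untouched.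

## Compound list

1 | (2Z)-oct-2-en-1-ol | CCCCC/C=C\CO | starting material
2 | [(2R,3S)-3-pentyloxiran-2-yl]methanol | OC[C@H]1O[C@H]1CCCCC | intermediate
3 | (triphenylphosphoranylidene)acetaldehyde | O=CC=P(c1ccccc1)(c1ccccc1)c1ccccc1 | starting material
4 | (2S,3S)-3-pentyloxirane-2-carbaldehyde | O=C[C@H]1O[C@H]1CCCCC | intermediate
5 | (2E)-3-[(2R,3S)-3-pentyloxiran-2-yl]prop-2-enal | O=C/C=C/[C@H]1O[C@H]1CCCCC | intermediate
6 | 1-(phenylsulfonyl)propan-2-one | CC(=O)CS(=O)(=O)c1ccccc1 | starting material
7 | dilithium α,γ-dianion of 1-(phenylsulfonyl)propan-2-one | [Li+].[Li+].C=C([O-])[CH-]S(=O)(=O)c1ccccc1 | intermediate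
8 | (5E)-4-hydroxy-6-[(2R,3S)-3-pentyloxiran-2-yl]-1-(phenylsulfonyl)hex-5-en-2-one (both C4 epimers) | O=C(CS(=O)(=O)c1ccccc1)CC(O)/C=C/[C@H]2O[C@H]2CCCCC | intermediate
9 | (2R,3S)-4-hydroxy-3-[(1E,3S)-3-hydroxyoct-1-en-1-yl]-2-(phenylsulfonyl)cyclopentan-1-one (both C4 epimers) | CCCCC[C@H](O)/C=C/[C@H]1C(O)CC(=O)[C@@H]1S(=O)(=O)c2ccccc2 | intermediate
10 | (4-carboxybutyl)triphenylphosphonium bromide | OC(=O)CCCC[P+](c1ccccc1)(c1ccccc1)c1ccccc1.[Br-] | starting material
11 | [(tert-butyldimethylsilyl)oxy]acetaldehyde | O=CCO[Si](C)(C)C(C)(C)C | starting material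
12 | sodium 5-(triphenylphosphoranylidene)pentanoate | [Na+].[O-]C(=O)CCCC=P(c1ccccc1)(c1ccccc1)c1ccccc1 | intermediate
13 | sodium (5Z)-7-[(tert-butyldimethylsilyl)oxy]hept-5-enoate | [Na+].[O-]C(=O)CCC/C=C\CO[Si](C)(C)C(C)(C)C | intermediate
14 | methyl (5Z)-7-hydroxyhept-5-enoate | COC(=O)CCC/C=C\CO | intermediate
15 | methyl (5Z)-7-bromohept-5-enoate | COC(=O)CCC/C=C\CBr | intermediate
16 | methyl (5Z)-7-[(1S,2S)-3-hydroxy-2-[(1E,3S)-3-hydroxyoct-1-en-1-yl]-5-oxo-1-(phenylsulfonyl)cyclopentyl]hept-5-enoate (both C3 epimers) | CCCCC[C@H](O)/C=C/[C@H]1C(O)CC(=O)[C@@]1(C/C=C\CCCC(=O)OC)S(=O)(=O)c2ccccc2 | intermediate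
17 | methyl (5Z)-7-[(1R,2R)-3-hydroxy-2-[(1E,3S)-3-hydroxyoct-1-en-1-yl]-5-oxocyclopentyl]hept-5-enoate (both C3 epimers) | CCCCC[C@H](O)/C=C/[C@H]1C(O)CC(=O)[C@@H]1C/C=C\CCCC(=O)OC | intermediate
18 | methyl (5Z)-7-[(1R,2R)-3-(acetyloxy)-2-[(1E,3S)-3-(acetyloxy)oct-1-en-1-yl]-5-oxocyclopentyl]hept-5-enoate (both C3 epimers) | CCCCC[C@H](OC(C)=O)/C=C/[C@H]1C(OC(C)=O)CC(=O)[C@@H]1C/C=C\CCCC(=O)OC | intermediate
19 | methyl (5Z)-7-[(1R,2S)-2-[(1E,3S)-3-(acetyloxy)oct-1-en-1-yl]-5-oxocyclopent-3-en-1-yl]hept-5-enoate | CCCCC[C@@H](/C=C/[C@H]1C=CC(=O)[C@@H]1C/C=C\CCCC(=O)OC)OC(C)=O | target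

## Step count and risks

Total step count: 8. Longest linear sequence: 6 steps (steps 1, 2, 3, 6, 7, 8); steps 4 and 5 form the side branch.

Steps most likely to fail:

Step 3. The free C11 carbinol may intercept the allyl complex (dihydrofuran formation) or open the way to retro-aldol cleavage, kinetic O-alkylation of the β-keto sulfone may fail to revert, and exchange between palladium centres may erode the chirality transfer. The fallback sets out from the aldol adduct 8, isolated after aqueous work-up of the addition of 7 to 5, and comes back at 9. The carbinol is silylated (TBSCl, imidazole, DMF) to (5E)-4-[(tert-butyldimethylsilyl)oxy]-6-[(2R,3S)-3-pentyloxiran-2-yl]-1-(phenylsulfonyl)hex-5-en-2-one F1. This purified single substrate is cyclised with Pd2(dba)3·CHCl3 and dppe in THF at low catalyst loading to (2R,3S)-4-[(tert-butyldimethylsilyl)oxy]-3-[(1E,3S)-3-hydroxyoct-1-en-1-yl]-2-(phenylsulfonyl)cyclopentan-1-one F2, and HF·pyridine then returns 9. The approach changes from a telescoped cascade on the free aldol to a stepwise, protected sequence in which ring closure is the only event.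

Step 6. Alkylation at the hindered ring carbon may be slow, so that O-alkylation of the enolate, base-induced loss of the C11 hydroxyl or Z-to-E isomerisation of the allylic bromide compete. The fallback sets out from 9 and comes back at 17. Both hydroxyls are silylated (TBSCl, imidazole, DMF) to (2R,3S)-4-[(tert-butyldimethylsilyl)oxy]-3-[(1E,3S)-3-[(tert-butyldimethylsilyl)oxy]oct-1-en-1-yl]-2-(phenylsulfonyl)cyclopentan-1-one F3. The sodium enolate is formed irreversibly (NaH, DMF) and alkylated with 15 to methyl (5Z)-7-[(1S,2S)-3-[(tert-butyldimethylsilyl)oxy]-2-[(1E,3S)-3-[(tert-butyldimethylsilyl)oxy]oct-1-en-1-yl]-5-oxo-1-(phenylsulfonyl)cyclopentyl]hept-5-enoate F4. Desulfonylation with SmI2 as in step 7 should give methyl (5Z)-7-[(1R,2R)-3-[(tert-butyldimethylsilyl)oxy]-2-[(1E,3S)-3-[(tert-butyldimethylsilyl)oxy]oct-1-en-1-yl]-5-oxocyclopentyl]hept-5-enoate F5, and HF·pyridine in MeCN then releases 17. The change is from a protecting-group-free carbonate alkylation to a protected substrate that tolerates a preformed enolate and forcing conditions.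

Step 2. The α,β-epoxy aldehyde may epimerise or decompose while the weakly nucleophilic formyl ylide reacts slowly, and the product enal may be homologated a second time. The fallback sets out from 2 and comes back at 5. Compound 2 is oxidised as in step 2 and the crude aldehyde 4 is olefinated at the ester level with triethyl phosphonoacetate (LiCl, DBU, MeCN; Horner–Wadsworth–Emmons reaction) to ethyl (2E)-3-[(2R,3S)-3-pentyloxiran-2-yl]prop-2-enoate F6. Reduction with iBu2AlH (CH2Cl2, −78 °C) should give (2E)-3-[(2R,3S)-3-pentyloxiran-2-yl]prop-2-en-1-ol F7, and MnO2 in CH2Cl2 oxidises the allylic alcohol to 5. The approach changes from a direct formyl olefination to a faster phosphonate olefination followed by redox adjustment.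

## Further compounds

F1 | step 3 | (5E)-4-[(tert-butyldimethylsilyl)oxy]-6-[(2R,3S)-3-pentyloxiran-2-yl]-1-(phenylsulfonyl)hex-5-en-2-one | O=C(CS(=O)(=O)c1ccccc1)CC(O[Si](C)(C)C(C)(C)C)/C=C/[C@H]2O[C@H]2CCCCC
F2 | step 3 | (2R,3S)-4-[(tert-butyldimethylsilyl)oxy]-3-[(1E,3S)-3-hydroxyoct-1-en-1-yl]-2-(phenylsulfonyl)cyclopentan-1-one | CCCCC[C@H](O)/C=C/[C@H]1C(O[Si](C)(C)C(C)(C)C)CC(=O)[C@@H]1S(=O)(=O)c2ccccc2
F3 | step 6 | (2R,3S)-4-[(tert-butyldimethylsilyl)oxy]-3-[(1E,3S)-3-[(tert-butyldimethylsilyl)oxy]oct-1-en-1-yl]-2-(phenylsulfonyl)cyclopentan-1-one | CCCCC[C@H](O[Si](C)(C)C(C)(C)C)/C=C/[C@H]1C(O[Si](C)(C)C(C)(C)C)CC(=O)[C@@H]1S(=O)(=O)c2ccccc2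
F4 | step 6 | methyl (5Z)-7-[(1S,2S)-3-[(tert-butyldimethylsilyl)oxy]-2-[(1E,3S)-3-[(tert-butyldimethylsilyl)oxy]oct-1-en-1-yl]-5-oxo-1-(phenylsulfonyl)cyclopentyl]hept-5-enoate | CCCCC[C@H](O[Si](C)(C)C(C)(C)C)/C=C/[C@H]1C(O[Si](C)(C)C(C)(C)C)CC(=O)[C@@]1(C/C=C\CCCC(=O)OC)S(=O)(=O)c2ccccc2
F5 | step 6 | methyl (5Z)-7-[(1R,2R)-3-[(tert-butyldimethylsilyl)oxy]-2-[(1E,3S)-3-[(tert-butyldimethylsilyl)oxy]oct-1-en-1-yl]-5-oxocyclopentyl]hept-5-enoate | CCCCC[C@H](O[Si](C)(C)C(C)(C)C)/C=C/[C@H]1C(O[Si](C)(C)C(C)(C)C)CC(=O)[C@@H]1C/C=C\CCCC(=O)OC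
F6 | step 2 | ethyl (2E)-3-[(2R,3S)-3-pentyloxiran-2-yl]prop-2-enoate | CCOC(=O)/C=C/[C@H]1O[C@H]1CCCCC
F7 | step 2 | (2E)-3-[(2R,3S)-3-pentyloxiran-2-yl]prop-2-en-1-ol | OC/C=C/[C@H]1O[C@H]1CCCCC
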